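The trap I watched for was taking two nearly coinciding percent curves as proof that c(coupling partner) stays at saturation.

in all of them: gas 200 mM (held)
- west: substrate 1 M; run made earlier
- south: substrate 1.5 M; run made earlier
- flask: substrate 2.0 M; time 8.0 min

- west (time / min: double product / %): 0.833: 6.6; 1.33: 12.6; 2.00: 17.1; 3.00: 16.3; 5.00: 11.3
- south (time / min: double product / %): 0.833: 6.6; 1.33: 9.9; 2.00: 15.6; 3.00: 15.9; 5.00: 12.5

(readings scatter by 1 percentage point)

- for released group the idle adduct is counted in
- at the start none of coupling partner is dissolved
- steps thought possible: substrate + released group <-> idle adduct; coupling partner + mono adduct -> double product + released group; substrate + coupling partner -> mono adduct + released group; gas <-> coupling partner; coupling partner -> decomposition product; coupling partner + double product -> tris adduct + released group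

* when, up to 8.0 min, the flask holds most double product
* the amount of double product, in percent of the substrate charged, at that time
* earliest time at which at least nineteen twentieths of that best amount are there, in min
* latest time at which they still are, in min

The bench rule says that with the coupling partner held constant and the idle adduct set aside, each step is pseudo-first-order, so percent of charge against time does not depend on the charge. Applied honestly, it roughly fitted the highest readings, 17.1% at 2.00 min in the west run and 15.9% at 3.00 min in the south run, 1.2 percentage points apart against a scatter of 1 point; but at 1.33 min the west run read 12.6% and the south run 9.9%. The border lies in a ratio. I called the saturated coupling partner divided by the substrate charged the pool share: 0.100 in this flask, 0.200 in the west run. Each step takes one coupling partner, so bringing this flask's whole charge to double product takes 20.0 pools, against 10.0 in the west run. The rule needs uptake to refill the pool that often within minutes, and the readings don't show c(coupling partner). So I expected this flask's peak at the south run's time or later, and lower.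

The forecast put the best at 2.8 min with 15.5%, and the window from 2.1 min to 3.7 min, reasoning: “Dissolved partner probably stays fairly high”.

The flask gave 16.1% at 3.05 min, with the window from 2.41 min to 3.78 min, all four within the tolerance.

    substrate + released group ⇌ idle adduct, settled at all times (K = 1.19 M⁻¹)
    coupling partner + mono adduct → double product + released group (k = 0.176 M⁻¹ s⁻¹)
    substrate + coupling partner → mono adduct + released group (k = 0.0400 M⁻¹ s⁻¹)
    gas ⇌ coupling partner, rate k4*(csat - [coupling partner]) (kL = 0.112 s⁻¹)
    coupling partner → decomposition product (k = 5.54 × 10⁻⁶ s⁻¹)
    coupling partner + double product → tris adduct + released group (k = 0.0881 M⁻¹ s⁻¹)

The flask peaked with its pool below saturation: at 3.05 min, c(coupling partner) stood at 0.118 M, 58.8% of saturation. Counting one coupling partner for each step taken, the flask had by then drawn 9.04 pools. The neighbouring flask, stopped at 2.0 min, had drawn 6.01 pools, with c(coupling partner) at 0.108 M, 54.0% of saturation, double product at 13.7% and 39% of the charged substrate still unbound.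

(The runs were computed with constants of no real substance; scatter was added.)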